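All runs are calculated for substances that don't exist, noise included.

A plateau in product is easily misread as a dead catalyst, yet in the birch and elm runs the plateau moves with the solid reagent charged.

| setting | birch | elm | flask |
|---|---|---|---|
| left-handed substrate | 0.13 M | 0.13 M | 0.13 M |
| right-handed substrate | 0.13 M | 0.13 M | 0.13 M |
| solid reagent | 0.60 equiv | 0.90 equiv | 1.20 equiv |
| free catalyst | 0.27 mol% | 0.27 mol% | 0.27 mol% |
| remark | run made earlier | run made earlier |  |
| time |  |  | 2.5 h |

| run | time / h | left-handed product / % | right-handed product / % |
|---|---|---|---|
| birch | 0.417 | 6.5 | 15.1 |
| birch | 0.833 | 8.3 | 21.4 |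
| birch | 1.33 | 8.5 | 21.0 |
| birch | 1.50 | 8.8 | 21.7 |
| birch | 2.00 | 8.3 | 22.0 |
| birch | 2.50 | 9.3 | 21.3 |
| birch | 3.00 | 9.3 | 21.3 |
| elm | 0.167 | 2.3 | 5.9 |
| elm | 0.500 | 9.5 | 24.6 |
| elm | 0.833 | 12.5 | 30.1 |
| elm | 1.33 | 13.1 | 31.7 |
| elm | 2.00 | 13.0 | 31.1 |
| elm | 2.50 | 12.8 | 32.5 |
| elm | 3.00 | 12.9 | 31.7 |

(scatter of a reading: 0.5 percentage points)

- free catalyst is single-handed; left-handed substrate and right-handed substrate are mirror images of each other, charged as a racemate, each of them at the stated concentration
- solid reagent is a solid; its amount is given per volume of the solution
- reactions considered so far: free catalyst + right-handed substrate <-> catalyst intermediate B; partner + catalyst intermediate A -> free catalyst + left-handed product; free catalyst + left-handed substrate <-> catalyst intermediate A; 2 free catalyst -> spent catalyst; left-handed substrate <-> right-handed substrate; solid reagent <-> partner; partner + catalyst intermediate B -> free catalyst + right-handed product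
- at the start none of the solid reagent is in solution
- an excess is the difference of the two amounts in percent of their sum
- an excess is below zero if the other one leads

- excess of left-handed product over right-handed product in the product at 15 min
- excess of left-handed product over right-handed product in the product at 2.5 h
- part of the left-handed substrate and right-handed substrate charged together that has reacted at 2.5 h

Averaged over birch and elm, the last readings give 0.503 of the two substrates together per equivalent. This yield per equivalent, conversion at the plateau over equivalents of solid reagent charged, is the number to carry. One partner makes one product and equivalents are counted on one substrate, so the ceiling stands at 0.5, and solid reagent reads as the limiting reagent. For the flask, my reckoning is 60.3%.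

The objection is that the flask needs more turnover than either run showed, and the catalyst might fail first. At the pace of elm over its first 0.500 h, the reckoned time to that conversion is 0.885 h, shorter than 2.5 h, which leaves room for a sagging pace.

A second doubt concerns the excess, which could drift as the substrates run down. Elm reads −43.9% at its first point, from readings of 2.3% and 5.9% that each carry a scatter of 0.5 percentage points, and −42.2% on its plateau. My reckoning therefore keeps the plateau value at both asked times.

The forecast gave −42.5% (−47% to −39%), −40% (−44% to −33%) and a conversion of 58% (51% to 61%), the conversion lying below my reckoning: “At 1.20 equiv I expect about 60%, perhaps slightly less if catalyst loss starts to bite.”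

    free catalyst + right-handed substrate ⇌ catalyst intermediate B (K = 27.5 /M, k = 8380 /M/min)
    partner + catalyst intermediate A → free catalyst + left-handed product (k = 477 /M/min)
    free catalyst + left-handed substrate ⇌ catalyst intermediate A (K = 5.30 /M, k = 4860 /M/min)
    2 free catalyst → spent catalyst (k = 102 /M/min)
    left-handed substrate ⇌ right-handed substrate (k = 0.344 /min)
    solid reagent ⇌ partner, rate k6*(cs6 - [partner]) while solid is left; crystals form when [partner] > cs6 (solubility = 0.0800 M, k = 0.155 /min)
    partner + catalyst intermediate B → free catalyst + right-handed product (k = 231 /M/min)

The flask gives −42.0%, −41.9% and a conversion of 59.8%, each inside the forecast's range. Spent catalyst stands at 54.4% of the catalyst charged at 2.50 h, with solid reagent at 0%. The yield per equivalent had promised 60.3%, which is 0.49 points above the flask.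

For a neighbouring flask charged with 2.00 equiv, the yield per equivalent promises 101%. The computed conversion is lower, 92.2%, with partner at 0.0202 M still in solution at 2.50 h, worth 7.78% of the two substrates.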